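**Retrosynthetic overview**
Farnesane numbering is used. Ring B is C1–C6 (C2–Br, C3–Cl/CH3). Ring A is C6–C11 (C7–CH3, C7=C8, C10–Br, C11 gem-dimethyl). C6 is the spiro carbon.
The last disconnection is C1–C6, which closes ring B. C6 of a tetrasubstituted ring-A alkene (C6=C7) alkylates the primary carbon C1 of a saturated β-bromo triflate.
The enabling feature has two parts. C1 is a CH2 next to the C2–Br carbon, so a C1 sulfonate is a latent C1/C2 bromiranium. C6 sits next to the methyl-bearing C7, so C6=C7 can act as the nucleophile and the resulting C7 cation collapses to the C7=C8 alkene of the target.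
Ring A (C6–C11 bond, C10–Br) comes from a catalytic asymmetric bromonium cyclisation of the acyclic 6,10-diene. C2–Br and C3–Cl come from catalytic enantioselective bromochlorination of the (2Z)-allylic alcohol of farnesol.
Ring A is formed first (step 2) and ring B and the spiro centre last (step 4).

Key step: step 4

Assumption: 1 is bought as the pure (2Z,6E) isomer, and for both chiral catalysts the enantiomer that gives the stated configuration is used.

**Step 1**
Reactants: 1 (2Z,6E)-farnesol
Product: 2 (2S,3S,6E)-2-bromo-3-chloro-3,7,11-trimethyldodeca-6,10-dien-1-ol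
Conditions: NBS (1.05 equiv), ClTi(OiPr)3 (1.1 equiv), chiral tridentate Schiff-base ligand (20 mol %), hexanes, −20 °C
Reagents that add atoms: N-bromosuccinimide O=C1CCC(=O)N1Br; chlorotitanium triisopropoxide CC(C)O[Ti](Cl)(OC(C)C)OC(C)C
Why: Catalytic enantioselective bromochlorination of allylic alcohols (hydroxyl-directed, Ti-bound substrate) adds anti across the Z-alkene with chloride going to tertiary C3 and bromine to C2, so both centres are set at once with the ligand choosing the face (2S,3S), while the two unbound trisubstituted alkenes stay untouched.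

**Step 2**
Reactants: 2 (2S,3S,6E)-2-bromo-3-chloro-3,7,11-trimethyldodeca-6,10-dien-1-ol
Product: 3 (2S,3S)-2-bromo-5-[(1S,5R)-5-bromo-2,6,6-trimethylcyclohex-2-en-1-yl]-3-chloro-3-methylpentan-1-ol
Conditions: 1,3-dibromo-5,5-dimethylhydantoin (1.0 equiv), chiral BINOL-derived thiophosphoramide (10 mol %), toluene, −90 °C
Reagents that add atoms: 1,3-dibromo-5,5-dimethylhydantoin CC1(C)N(Br)C(=O)N(Br)C1=O
Why: In this catalytic asymmetric bromonium-induced polyene cyclisation the chiral Lewis-base/Br+ complex selects one face of the most accessible terminal C10=C11 alkene (C10 = R), C6 of the 6E-alkene opens the bromonium at C11 through a chair with equatorial bromine (6-endo, giving a transient C6–H centre with the side chain equatorial and cis to Br), and the C7 cation can only lose a proton because the C2=C3 π bond no longer exists.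

**Step 3**
Reactants: 3 (2S,3S)-2-bromo-5-[(1S,5R)-5-bromo-2,6,6-trimethylcyclohex-2-en-1-yl]-3-chloro-3-methylpentan-1-ol
Product: 4 primary triflate of 3
Conditions: Tf2O (1.1 equiv), 2,6-di-tert-butyl-4-methylpyridine (1.1 equiv), CH2Cl2, −78 °C; cold pentane filtration, used at once
Reagents that add atoms: triflic anhydride O=S(=O)(OS(=O)(=O)C(F)(F)F)C(F)(F)F
Why: This is a standard O-triflation of a primary alcohol under hindered-base buffering that touches no stereocentre, and 4 can be handled briefly because neither carbon of its C7=C8 alkene can reach C1 through a ring smaller than seven atoms.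

**Step 4**
Reactants: 4 primary triflate of 3
Product: 7 (2S,3S,6S,10R)-2,10-dibromo-3-chloro-α-chamigrene (target), via tetrasubstituted-alkene triflate 5 (not isolated), via spiro C7 cation 6 (not isolated)
Conditions: TfOH (20 mol %), CH2Cl2–MeNO2 4:1 (0.005 M), −40 → 0 °C; Et3N quench
Reagents that add atoms: none
Why: Proposed new method: catalytic TfOH reversibly protonates the ring-A alkene of 4 to the tertiary C7 cation, so the endocyclic isomer, any exocyclic isomer and the C6–H stereocentre all drain into the tetrasubstituted C6=C7 isomer 5, the only one whose nucleophilic carbon (C6) reaches C1 through a six-membered transition state; C6 then displaces the primary triflate with anchimeric help from the C2 bromine (bromiranium-like C1), giving the tertiary spiro cation 6, which loses H8 to the endocyclic C7=C8 alkene and regenerates TfOH. The closest known reaction types are the π-route solvolytic cyclisation of alkenyl sulfonates, the acid-induced monocyclofarnesyl-to-chamigrene spirocyclisation and the capture of bromiranium ions by alkenes, and what is new is joining a saturated β-bromo triflate to an alkene nucleophile that is generated in situ by isomerisation. Ring B closes 6-exo-tet at C1 (6-endo with respect to the C1/C2 bromiranium), with the C6=C7 π bond exocyclic to the new ring. The only new stereocentre, C6, is set by the tether: backside opening at C1 forces C2–Br anti to the new C1–C6 bond and therefore equatorial in the chair-like transition state, the (2S,3S) centres then fix that chair (Cl equatorial, C3-methyl axial), and in it the quaternary C11 takes the equatorial site and the flat C7 the axial site, which is 6S. No bond to C2, C3 or C10 is broken on the productive path, so these centres are carried through unchanged. The step needs attack at C1 rather than C2, which the crowding of C2 next to quaternary C3 secures, and it needs the C3–Cl bond to survive, which the weakly ionising medium, the low temperature and the deactivating vicinal bromine secure.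

**Compound list**
1 | (2Z,6E)-farnesol | CC(C)=CCC/C(C)=C/CC/C(C)=C\CO | starting material
2 | (2S,3S,6E)-2-bromo-3-chloro-3,7,11-trimethyldodeca-6,10-dien-1-ol | CC(C)=CCC/C(C)=C/CC[C@](C)(Cl)[C@@H](Br)CO | intermediate
3 | (2S,3S)-2-bromo-5-[(1S,5R)-5-bromo-2,6,6-trimethylcyclohex-2-en-1-yl]-3-chloro-3-methylpentan-1-ol | CC1=CC[C@@H](Br)C(C)(C)[C@H]1CC[C@](C)(Cl)[C@@H](Br)CO | intermediate
4 | primary triflate of 3 | CC1=CC[C@@H](Br)C(C)(C)[C@H]1CC[C@](C)(Cl)[C@@H](Br)COS(=O)(=O)C(F)(F)F | intermediate
5 | (2S,3S)-2-bromo-5-[(5R)-5-bromo-2,6,6-trimethylcyclohex-1-en-1-yl]-3-chloro-3-methylpentyl triflate (C6=C7 isomer of 4) | CC1=C(CC[C@](C)(Cl)[C@@H](Br)COS(=O)(=O)C(F)(F)F)C(C)(C)[C@H](Br)CC1 | intermediate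
6 | spiro[5.5]undecyl cation with the charge at C7 (ring B closed, C6 = S) | C[C+]1CC[C@@H](Br)C(C)(C)[C@]12CC[C@](C)(Cl)[C@@H](Br)C2 | intermediate
7 | (2S,3S,6S,10R)-2,10-dibromo-3-chloro-α-chamigrene | CC1=CC[C@@H](Br)C(C)(C)[C@]12CC[C@](C)(Cl)[C@@H](Br)C2 | target

**Total step count:** 4. **Longest linear sequence:** 4.

**Steps most likely to fail**

**Step 4.** Closure may be sluggish or poorly face-selective. The intrinsic bias of ring A is attack anti to the pseudo-axial C11 methyl when C10–Br is equatorial, and this opposes the face that the tether imposes. The triflate may instead undergo a 1,2-bromine shift or solvolysis. The C7 cation may undergo hydride or methyl shifts.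

The fallback uses known chemistry, with an allyl cation as the electrophile and the ring-B halogens installed last. It sets out from 1 and returns at 7.
- Acetylation (Ac2O, pyridine) gives (2Z,6E)-farnesyl acetate F1.
- The asymmetric bromocyclisation of step 2 stops at the monocycle, because the alkene bearing the allylic acetate is the least nucleophilic, and gives (2Z)-5-[(1S,5R)-5-bromo-2,6,6-trimethylcyclohex-2-en-1-yl]-3-methylpent-2-en-1-yl acetate F2.
- SnCl4 in MeNO2 (or HCO2H) ionises the allylic acetate, and the classical monocyclofarnesyl-to-chamigrene cation–olefin spirocyclisation gives (6S,10R)-10-bromo-α-chamigrene F3, with C6 epimers removed by chromatography.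
- Anti, Markovnikov bromochlorination of the less hindered ring-B alkene (NBS, Et4NCl, CH2Cl2) leads to 7.

**Step 2.** Bromonium transfer may show low face selectivity or site selectivity (competing attack at C6=C7). The free hydroxyl may interfere with the catalyst.

The fallback replaces catalyst control with diastereomer separation. It sets out from 2 and returns at 3. Achiral bromodiethylsulfonium bromopentachloroantimonate in MeNO2 at −25 °C cyclises 2 to 3 together with the ring-A antipodal isomer (2S,3S)-2-bromo-5-[(1R,5S)-5-bromo-2,6,6-trimethylcyclohex-2-en-1-yl]-3-chloro-3-methylpentan-1-ol F4. Because C2 and C3 are already single, the two are diastereomers and are separated by preparative HPLC.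

**Step 1.** Enantioselectivity may be eroded on the Z-trisubstituted allylic alcohol, or regiocontrol of halide delivery may be lost.

The fallback replaces asymmetric catalysis with resolution. It sets out from 1 and returns at 2. The ligand-free, still hydroxyl-directed reaction (NBS, ClTi(OiPr)3) gives 2 together with its enantiomer (2R,3R,6E)-2-bromo-3-chloro-3,7,11-trimethyldodeca-6,10-dien-1-ol F5. Lipase-catalysed kinetic resolution (Pseudomonas cepacia lipase, vinyl acetate, MTBE) acylates the unwanted antipode to (2R,3R,6E)-2-bromo-3-chloro-3,7,11-trimethyldodeca-6,10-dien-1-yl acetate F6, and unreacted 2 is separated by chromatography.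

**Further compounds**
F1 | step 4 | (2Z,6E)-farnesyl acetate | CC(C)=CCC/C(C)=C/CC/C(C)=C\COC(C)=O
F2 | step 4 | (2Z)-5-[(1S,5R)-5-bromo-2,6,6-trimethylcyclohex-2-en-1-yl]-3-methylpent-2-en-1-yl acetate | CC1=CC[C@@H](Br)C(C)(C)[C@H]1CC/C(C)=C\COC(C)=O
F3 | step 4 | (6S,10R)-10-bromo-α-chamigrene | CC1=CC[C@@H](Br)C(C)(C)[C@]12CCC(C)=CC2
F4 | step 2 | (2S,3S)-2-bromo-5-[(1R,5S)-5-bromo-2,6,6-trimethylcyclohex-2-en-1-yl]-3-chloro-3-methylpentan-1-ol | CC1=CC[C@H](Br)C(C)(C)[C@@H]1CC[C@](C)(Cl)[C@@H](Br)CO
F5 | step 1 | (2R,3R,6E)-2-bromo-3-chloro-3,7,11-trimethyldodeca-6,10-dien-1-ol | CC(C)=CCC/C(C)=C/CC[C@@](C)(Cl)[C@H](Br)CO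
F6 | step 1 | (2R,3R,6E)-2-bromo-3-chloro-3,7,11-trimethyldodeca-6,10-dien-1-yl acetate | CC(C)=CCC/C(C)=C/CC[C@@](C)(Cl)[C@H](Br)COC(C)=O
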